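**Retrosynthetic overview**
- The target is cut first at its 17 phenol protecting groups (global hydrogenolysis) and at both gallate esters (one double acylation of a diol).
- The key disconnection is the C8–C2' diarylmethine bond: a ring-opened upper half as a benzylic cation, an intact benzylated flavan as the arene (Friedel–Crafts).
- The two halves come from the two enantiomers of gallocatechin. The upper half is opened and capped with a thiol first, so only it can become the electrophile; its bought C3 centre directs the new C2' centre.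
- No ring is built. The chroman ring of the lower half is bought and kept; the pyran ring of the upper half is opened in step 1.

Assumption: (+)-gallocatechin, (−)-gallocatechin and 3,4,5-tris(benzyloxy)benzoyl chloride are bought; primed locants (C2', C3', C4') are the three-carbon chain of the ring-opened upper half, numbered as in its parent flavan.

**Step 1**
Reactants: 1 (+)-gallocatechin
Product: 3 (2S)-1-(benzylsulfanyl)-1-(3,4,5-trihydroxyphenyl)-3-(2,4,6-trihydroxyphenyl)propan-2-ol as both C1 epimers, via para-quinone methide 2 (not isolated)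
Conditions: BnSH (10 equiv), aq. NaOH (pH 12)/EtOH 1:1, degassed, Ar, 40 °C; then AcOH to pH 5
Reagents that add atoms: phenylmethanethiol (benzyl mercaptan), SCc1ccccc1
Why: The 4'-phenoxide opens the pyran ring by retro-oxa-Michael (E1cB) cleavage of O1–C2 to quinone methide 2, and excess soft thiolate adds 1,6 (thia-Michael) in competition with re-closure, as known for catechin; the bought C3 centre is untouched and the new C–S centre is erased in step 4.

**Step 2**
Reactants: 3 ring-opened thioether hexaphenol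
Product: 4 (2S)-1-(benzylsulfanyl)-1-[3,4,5-tris(benzyloxy)phenyl]-3-[2,4,6-tris(benzyloxy)phenyl]propan-2-ol as both C1 epimers
Conditions: BnBr (7 equiv), K2CO3, DMF, 0 °C to rt, Ar
Reagents that add atoms: benzyl bromide, BrCc1ccccc1
Why: Williamson etherification caps the six phenols while K2CO3 leaves the secondary alcohol alone, and benzylating the 4'-oxygen and the ring A oxygen that used to close the pyran blocks both thiolate loss and re-closure; no stereocentre is touched.

**Step 3**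
Reactants: 5 (−)-gallocatechin
Product: 6 (2S,3R)-5,7-bis(benzyloxy)-2-[3,4,5-tris(benzyloxy)phenyl]-3,4-dihydro-2H-chromen-3-ol
Conditions: BnBr (5.5 equiv), K2CO3, DMF, 0 °C to rt, Ar
Reagents that add atoms: benzyl bromide, BrCc1ccccc1
Why: Williamson etherification of the five phenols under the standard catechin conditions leaves the 3-OH free and both bought stereocentres unchanged.

**Step 4**
Reactants: 4 hexa-O-benzyl thioether; 6 penta-O-benzyl-(−)-gallocatechin (3 equiv, excess recovered)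
Product: 8 (2S,3R)-5,7-bis(benzyloxy)-8-{(1R,2S)-2-hydroxy-1-[3,4,5-tris(benzyloxy)phenyl]-3-[2,4,6-tris(benzyloxy)phenyl]propyl}-2-[3,4,5-tris(benzyloxy)phenyl]-3,4-dihydro-2H-chromen-3-ol, via benzylic cation 7 (not isolated)
Conditions: AgBF4 (2 equiv), THF, 0 °C, dark, Ar
Reagents that add atoms: none
Why: Silver removes the benzylthio group to give cation 7, which alkylates C8 of 6 in an SN1-type Friedel–Crafts reaction (C6 sits between two benzyloxy groups and is more hindered), and the arene is expected to enter anti to the bulky 2,4,6-tris(benzyloxy)benzyl group and past the small free hydroxyl of the allylic-strain-minimised cation, so the bought (2S) carbinol sets the new centre as (1R); this facial preference is a steric prediction, not a certainty.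

**Step 5**
Reactants: 8 diol; 9 3,4,5-tris(benzyloxy)benzoyl chloride (3 equiv)
Product: 10 heptadeca-O-benzyl bis-gallate (full name in the list)
Conditions: DMAP (0.5 equiv), pyridine/CH2Cl2, 40 °C
Reagents that add atoms: none
Why: DMAP-catalysed esterification with the acid chloride acylates both secondary alcohols at oxygen, with retention at both carbinol centres.

**Step 6**
Reactants: 10 heptadeca-O-benzyl bis-gallate
Product: 11 target, (2S,3R)-5,7-dihydroxy-2-(3,4,5-trihydroxyphenyl)-8-{(1R,2S)-1-(3,4,5-trihydroxyphenyl)-3-(2,4,6-trihydroxyphenyl)-2-[(3,4,5-trihydroxybenzoyl)oxy]propyl}-3,4-dihydro-2H-chromen-3-yl 3,4,5-trihydroxybenzoate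
Conditions: H2 (1 atm), Pd(OH)2/C, THF/MeOH 1:1, rt; filtered and freeze-dried under Ar
Reagents that add atoms: none
Why: Catalytic hydrogenolysis removes the 17 benzyl aryl ethers under neutral conditions that spare the two esters, the diarylmethine C–C bond and the chroman ether, and touches no stereocentre.

**Compound list**
1 | (+)-gallocatechin, (2R,3S)-2-(3,4,5-trihydroxyphenyl)-3,4-dihydro-2H-chromene-3,5,7-triol | Oc1cc(O)c2c(c1)O[C@H](c1cc(O)c(O)c(O)c1)[C@@H](O)C2 | starting material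
2 | para-quinone methide, 4-[(2S)-2-hydroxy-3-(2,4,6-trihydroxyphenyl)propylidene]-2,6-dihydroxycyclohexa-2,5-dien-1-one | O[C@@H](Cc1c(O)cc(O)cc1O)C=C1C=C(O)C(=O)C(O)=C1 | intermediate
3 | (2S)-1-(benzylsulfanyl)-1-(3,4,5-trihydroxyphenyl)-3-(2,4,6-trihydroxyphenyl)propan-2-ol, both C1 epimers | O[C@@H](Cc1c(O)cc(O)cc1O)C(SCc1ccccc1)c1cc(O)c(O)c(O)c1 | intermediate
4 | (2S)-1-(benzylsulfanyl)-1-[3,4,5-tris(benzyloxy)phenyl]-3-[2,4,6-tris(benzyloxy)phenyl]propan-2-ol, both C1 epimers | O[C@@H](Cc1c(OCc2ccccc2)cc(OCc2ccccc2)cc1OCc1ccccc1)C(SCc1ccccc1)c1cc(OCc2ccccc2)c(OCc2ccccc2)c(OCc2ccccc2)c1 | intermediate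
5 | (−)-gallocatechin, (2S,3R)-2-(3,4,5-trihydroxyphenyl)-3,4-dihydro-2H-chromene-3,5,7-triol | Oc1cc(O)c2c(c1)O[C@@H](c1cc(O)c(O)c(O)c1)[C@H](O)C2 | starting material
6 | (2S,3R)-5,7-bis(benzyloxy)-2-[3,4,5-tris(benzyloxy)phenyl]-3,4-dihydro-2H-chromen-3-ol | O(Cc1ccccc1)c1cc(OCc2ccccc2)c2c(c1)O[C@@H](c1cc(OCc3ccccc3)c(OCc3ccccc3)c(OCc3ccccc3)c1)[C@H](O)C2 | intermediate
7 | 2-hydroxy-1-[3,4,5-tris(benzyloxy)phenyl]-3-[2,4,6-tris(benzyloxy)phenyl]propan-1-ylium tetrafluoroborate, carbinol configuration as in 4 | O[C@@H](Cc1c(OCc2ccccc2)cc(OCc2ccccc2)cc1OCc1ccccc1)[CH+]c1cc(OCc2ccccc2)c(OCc2ccccc2)c(OCc2ccccc2)c1.F[B-](F)(F)F | intermediate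
8 | (2S,3R)-5,7-bis(benzyloxy)-8-{(1R,2S)-2-hydroxy-1-[3,4,5-tris(benzyloxy)phenyl]-3-[2,4,6-tris(benzyloxy)phenyl]propyl}-2-[3,4,5-tris(benzyloxy)phenyl]-3,4-dihydro-2H-chromen-3-ol | O[C@@H](Cc1c(OCc2ccccc2)cc(OCc2ccccc2)cc1OCc1ccccc1)[C@H](c1cc(OCc2ccccc2)c(OCc2ccccc2)c(OCc2ccccc2)c1)c1c(OCc2ccccc2)cc(OCc2ccccc2)c2c1O[C@@H](c1cc(OCc3ccccc3)c(OCc3ccccc3)c(OCc3ccccc3)c1)[C@H](O)C2 | intermediate
9 | 3,4,5-tris(benzyloxy)benzoyl chloride | O=C(Cl)c1cc(OCc2ccccc2)c(OCc2ccccc2)c(OCc2ccccc2)c1 | starting material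
10 | (2S,3R)-5,7-bis(benzyloxy)-2-[3,4,5-tris(benzyloxy)phenyl]-8-{(1R,2S)-1-[3,4,5-tris(benzyloxy)phenyl]-3-[2,4,6-tris(benzyloxy)phenyl]-2-{[3,4,5-tris(benzyloxy)benzoyl]oxy}propyl}-3,4-dihydro-2H-chromen-3-yl 3,4,5-tris(benzyloxy)benzoate | O=C(O[C@@H](Cc1c(OCc2ccccc2)cc(OCc2ccccc2)cc1OCc1ccccc1)[C@H](c1cc(OCc2ccccc2)c(OCc2ccccc2)c(OCc2ccccc2)c1)c1c(OCc2ccccc2)cc(OCc2ccccc2)c2c1O[C@@H](c1cc(OCc3ccccc3)c(OCc3ccccc3)c(OCc3ccccc3)c1)[C@H](OC(=O)c1cc(OCc3ccccc3)c(OCc3ccccc3)c(OCc3ccccc3)c1)C2)c1cc(OCc2ccccc2)c(OCc2ccccc2)c(OCc2ccccc2)c1 | intermediate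
11 | (2S,3R)-5,7-dihydroxy-2-(3,4,5-trihydroxyphenyl)-8-{(1R,2S)-1-(3,4,5-trihydroxyphenyl)-3-(2,4,6-trihydroxyphenyl)-2-[(3,4,5-trihydroxybenzoyl)oxy]propyl}-3,4-dihydro-2H-chromen-3-yl 3,4,5-trihydroxybenzoate | O=C(O[C@@H](Cc1c(O)cc(O)cc1O)[C@H](c1cc(O)c(O)c(O)c1)c1c(O)cc(O)c2c1O[C@@H](c1cc(O)c(O)c(O)c1)[C@H](OC(=O)c1cc(O)c(O)c(O)c1)C2)c1cc(O)c(O)c(O)c1 | target

**Totals**
Total step count: 6. Longest linear sequence: 5 (steps 1, 2, 4, 5, 6).

**Steps most likely to fail**

Step 4 (coupling). The cation may re-close onto its own ring A benzyloxy oxygen with loss of benzyl faster than the hindered arene 6 attacks, and the ratio at the new diarylmethine centre may be low or reversed. The fallback sets out from 4 and changes the nucleophile and the order of events. Compound 4 is coupled with unprotected (−)-gallocatechin 5 (AgBF4, THF, 0 °C). The free phloroglucinol-type ring A of 5 is far more nucleophilic than its dibenzyl ether, and its 7-OH can hydrogen-bond to the carbinol oxygen of the cation and deliver C8 on that face. This gives (2S,3R)-8-{(1R,2S)-2-hydroxy-1-[3,4,5-tris(benzyloxy)phenyl]-3-[2,4,6-tris(benzyloxy)phenyl]propyl}-2-(3,4,5-trihydroxyphenyl)-3,4-dihydro-2H-chromene-3,5,7-triol F1. Its five phenols are then benzylated (BnBr, K2CO3, DMF), and the route is rejoined at 8.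

Step 1 (ring opening). The pyrogallol ring may autoxidise at pH 12, or ring A may attack the quinone methide through carbon (catechinic-acid-type rearrangement). The fallback sets out from 1 and protects before opening. The five phenols of 1 are benzylated (BnBr, K2CO3, DMF) to penta-O-benzyl-(+)-gallocatechin F2. The pyran ring is then opened under acid instead of base (BnSH 10 equiv, catalytic TfOH, 1,1,1,3,3,3-hexafluoropropan-2-ol/CH2Cl2, 0 °C); the hard acid activates the ring ether but not the product sulfide. This gives (2S)-1-(benzylsulfanyl)-3-[2,4-bis(benzyloxy)-6-hydroxyphenyl]-1-[3,4,5-tris(benzyloxy)phenyl]propan-2-ol F3. The one freed phenol is benzylated (BnBr, K2CO3, DMF), and the route is rejoined at 4.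

Step 2 (hexabenzylation). The free phloroglucinol ring of 3 may be benzylated at carbon, and the 4'-phenoxide may expel thiolate before it is capped. The fallback sets out from 3 and masks the phenols first. Compound 3 is peracetylated (Ac2O, pyridine, rt) to (2S)-1-(benzylsulfanyl)-1-(3,4,5-triacetoxyphenyl)-3-(2,4,6-triacetoxyphenyl)propan-2-yl acetate F4. It is then treated with BnBr and K2CO3 in DMF/MeOH (rt to 40 °C). Methanolysis frees one phenoxide at a time from a ring that is still electron-poor, and each is O-benzylated at once; the alkyl acetate is methanolysed in the same pot. The route is rejoined at 4.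

**Further compounds**
F1 | step 4 | (2S,3R)-8-{(1R,2S)-2-hydroxy-1-[3,4,5-tris(benzyloxy)phenyl]-3-[2,4,6-tris(benzyloxy)phenyl]propyl}-2-(3,4,5-trihydroxyphenyl)-3,4-dihydro-2H-chromene-3,5,7-triol | O[C@@H](Cc1c(OCc2ccccc2)cc(OCc2ccccc2)cc1OCc1ccccc1)[C@H](c1cc(OCc2ccccc2)c(OCc2ccccc2)c(OCc2ccccc2)c1)c1c(O)cc(O)c2c1O[C@@H](c1cc(O)c(O)c(O)c1)[C@H](O)C2
F2 | step 1 | (2R,3S)-5,7-bis(benzyloxy)-2-[3,4,5-tris(benzyloxy)phenyl]-3,4-dihydro-2H-chromen-3-ol | O(Cc1ccccc1)c1cc(OCc2ccccc2)c2c(c1)O[C@H](c1cc(OCc3ccccc3)c(OCc3ccccc3)c(OCc3ccccc3)c1)[C@@H](O)C2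
F3 | step 1 | (2S)-1-(benzylsulfanyl)-3-[2,4-bis(benzyloxy)-6-hydroxyphenyl]-1-[3,4,5-tris(benzyloxy)phenyl]propan-2-ol, both C1 epimers | O[C@@H](Cc1c(O)cc(OCc2ccccc2)cc1OCc1ccccc1)C(SCc1ccccc1)c1cc(OCc2ccccc2)c(OCc2ccccc2)c(OCc2ccccc2)c1
F4 | step 2 | (2S)-1-(benzylsulfanyl)-1-(3,4,5-triacetoxyphenyl)-3-(2,4,6-triacetoxyphenyl)propan-2-yl acetate, both C1 epimers | CC(=O)O[C@@H](Cc1c(OC(C)=O)cc(OC(C)=O)cc1OC(C)=O)C(SCc1ccccc1)c1cc(OC(C)=O)c(OC(C)=O)c(OC(C)=O)c1
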